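The acid is traced back to the methyl of an isopropenyl group (C17), C8–H to a C8 methyl ester, the C12 CH2 to a ketone, and C13–C15 to a cross-coupling. Ring A is then cut at C9–C11 and C8–C14 in one [4+2] operation.
Ring A (C8, C9, C11, C12, C13, C14) is fused to the δ-lactone ring (C7, O, C20, C10, C9, C8) along C8–C9. C8 is α to the lactone carbonyl C7 and C9 is bonded to the quaternary spiro carbon C10, so a C8=C9 lactone alkene with a second ester on C8 is a doubly activated dienophile whose two faces C10 makes unequal.
The dienophile is cut at C8=C9 (Knoevenagel), C20O–C7 (acylation), C3–O (oxa-Michael), C10–C20 and C10–C9 (two enolate bond formations) and C5–C6 (conjugate vinylation of a bought dienone).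
In the forward direction the rings arise in this order: six-membered carbocycle (bought), tetrahydrofuran bridge giving the 6-oxabicyclo[3.2.1]octanone, spiro dihydropyranone, ring A, then the side chain.
C5 comes from a rhodium/(S)-BINAP 1,4-addition, C10 from aldol attack anti to the C5 vinyl group, and C3 from the one-carbon tether. C9 comes from the face choice and C8 from the suprafacial course of the cycloaddition. C13 and the final C8–H come from protonations that end in the equatorial side chain and the cis ring fusion, both the more stable arrangements.

Key step: step 9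

Numbering (kept for all intermediates): C1 ketone, C2 CH2, C3 O-bearing bridgehead, C4 CMe2, C5 bridgehead CH, C6 ether CH2, C7 lactone C=O, C8/C9 ring-fusion carbons, C10 spiro carbon, C11–C14 rest of ring A, C15(=C16H2)–C17 side chain, C20 lactone OCH2. The target is (3S,5S,8S,9R,10S,13R).
Assumption: (S)-BINAP is taken to deliver the vinyl group to the same enone face as in the parent cyclohexenone series, which corresponds to the (S)-vinyl enone. If the sense proves opposite, (R)-BINAP is used.

Step 1
Reactants: 1 4,4-dimethylcyclohexa-2,5-dien-1-one; 2 potassium vinyltrifluoroborate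
Product: 3 (S)-4,4-dimethyl-5-vinylcyclohex-2-en-1-one
Conditions: [Rh(cod)2]BF4 (3 mol%), (S)-BINAP (3.5 mol%), Et3N (2 equiv), toluene/H2O, 40 °C, 1 in slight excess
Reagents that add atoms: none
Why: Hayashi–Miyaura asymmetric 1,4-addition, in which the alkenylrhodium species formed by transmetalation inserts one of the two homotopic enone alkenes of 1 inside the (S)-BINAP pocket, so the dienone is desymmetrised and C5 is set, while the excess of 1 and the greater crowding of C3 in 3 hold back a second addition.

Step 2
Reactants: 3 (S)-4,4-dimethyl-5-vinylcyclohex-2-en-1-one; 4 benzyl chloromethyl ether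
Product: 5 (5R,6S)-6-(benzyloxymethyl)-4,4-dimethyl-5-vinylcyclohex-2-en-1-one (CH2OBn trans to vinyl)
Conditions: LiN(iPr)2, THF, −78 °C; then 4, DMPU, −78 → −20 °C
Reagents that add atoms: none
Why: Kinetic enolate alkylation (SN2), which is regiodefined because C4 carries no hydrogen and only the α′-proton at C10 can be removed; the cross-conjugated lithium enolate takes up C9 at carbon anti to the vinyl group, and the C10 configuration is of no consequence since step 3 flattens this centre again.

Step 3
Reactants: 5 benzyloxymethyl enone; 6 formaldehyde (monomer in THF, from cracked paraformaldehyde)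
Product: 7 (5S,6S)-6-(benzyloxymethyl)-6-(hydroxymethyl)-4,4-dimethyl-5-vinylcyclohex-2-en-1-one (C20H2OH trans and C9H2OBn cis to vinyl)
Conditions: LiN(iPr)2, THF, −78 °C; 6, −78 °C; AcOH quench at −78 °C
Reagents that add atoms: none
Why: Aldol addition of a fully substituted lithium enolate to formaldehyde, in which allylic strain with the in-plane CH2OBn group turns the C5 vinyl group pseudoaxial, so the small electrophile bonds to the opposite face and the quaternary C10 arises with C20 trans and C9 cis to C6, while the low temperature and cold acidic quench suppress loss of benzyloxide and retro-aldol cleavage.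

Step 4
Reactants: 7 hydroxymethyl enone; 8 methyl malonyl chloride
Product: 9 methyl malonate ester of 7 at the C20 oxygen
Conditions: pyridine, CH2Cl2, 0 °C
Reagents that add atoms: none
Why: Acylation of a primary alcohol by an acid chloride, which brings in C7 and C8 at the right oxidation level and also blocks retro-aldol loss of C20 and any addition of the C20 hydroxyl to the enone.

Step 5
Reactants: 9 malonate ester
Product: 10 C6 aldehyde (vinyl group of 9 cleaved to CHO)
Conditions: O3, CH2Cl2, −78 °C, Sudan Red 7B end point; then Me2S, −78 °C → rt
Reagents that add atoms: ozone, [O-][O+]=O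
Why: Ozonolysis with reductive work-up, in which the monosubstituted electron-neutral vinyl group is attacked far faster than the electron-poor, neopentyl-flanked C2=C3 enone bond, the dye end point spares the benzyl ether, and the neutral medium leaves C5 untouched.

Step 6
Reactants: 10 C6 aldehyde
Product: 12 oxa-bridged ketone (8,8-dimethyl-6-oxabicyclo[3.2.1]octan-3-one core with C3–O–C6 closed; C10 carries C9H2OBn on the bridge face and the C20 malonate on the other), via hydroxy enone 11 (not isolated)
Conditions: NaBH4 (0.5 equiv), CH2Cl2/MeOH, −78 °C; aqueous work-up; then CSA (10 mol%), CH2Cl2, rt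
Reagents that add atoms: none
Why: Chemoselective borohydride reduction of the aldehyde beside the conjugated hindered ketone, then acid-catalysed intramolecular oxa-Michael addition (5-exo-trig) helped by the C4 gem-dimethyl group; the one-carbon tether lets oxygen reach C3 only from the face that carries C6, so C5 sets C3.

Step 7
Reactants: 12 oxa-bridged benzyl ether
Product: 13 C9 primary alcohol
Conditions: H2 (1 atm), Pd/C, EtOAc, rt; used at once
Reagents that add atoms: none
Why: Catalytic hydrogenolysis of the benzyl ether in a molecule now free of alkenes, under neutral conditions that leave ketone, esters and bridging ether alone and give the 1,3-acyl shift between the C20 and C9 oxygens little chance.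

Step 8
Reactants: 13 C9 alcohol
Product: 15 spiro dienophile (3S,5S,10S): methyl 2-oxo-5,6-dihydropyran-3-carboxylate spiro-linked at its C5 (= C10) to C2 of 8,8-dimethyl-6-oxabicyclo[3.2.1]octan-3-one, via keto aldehyde 14 (not isolated)
Conditions: Dess–Martin periodinane, CH2Cl2, 0 °C → rt; short silica filtration; piperidine (10 mol%), AcOH (10 mol%), 4 Å MS, CH2Cl2, rt
Reagents that add atoms: none
Why: Dess–Martin oxidation followed by intramolecular Knoevenagel condensation, in which the tethered malonate methylene closes a six-membered ring on the aldehyde C9 (far more electrophilic than the neopentyl C1 ketone) and loss of water gives C8=C9 without touching a stereocentre; the β-keto aldehyde is not stored because amines can deformylate it.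

Step 9
Reactants: 15 spiro dienophile; 16 (E)-1-methoxy-3-(trimethylsilyloxy)buta-1,3-diene
Product: 18 cis-fused ring-A enone (C12 ketone and C13=C14; methyl ester on C8 and H on C9 on one face; C11 and C14 on the other; C11 on the C1 side of C10), via silyl enol ether cycloadduct 17 (not isolated)
Conditions: 16 (3 equiv), ZnCl2 (1 equiv), CH2Cl2, 0 °C → rt; then 0.1 M HCl, THF, 0 °C
Reagents that add atoms: none
Why: The lactone carbonyl C7 and the C8 ester, chelated by ZnCl2, lower the LUMO of C8=C9 and place its largest coefficient on C9, so the electron-rich diene 16 reacts in a normal-electron-demand, strongly asynchronous Diels–Alder reaction in which its CH2 terminus bonds to C9 (C9–C11) ahead of the methoxy-bearing terminus to C8 (C8–C14), and this polarity match fixes the regiochemistry. The closest known reaction type is the Lewis-acid-promoted cycloaddition of 1-alkoxy-3-silyloxy dienes to 3-alkoxycarbonyl-5,6-dihydro-2-pyranones and to 2-alkoxycarbonyl-4,4-dialkylcyclohexenones, whose β-carbon is neopentyl as it is here. Ring A is closed by an intermolecular [4+2] annulation in which both new σ-bonds form on the same face of the endocyclic alkene, so C11 and C14 are cis and the ring fusion is cis. C9 is controlled by the spiro stereocentre C10, because the diene passes the flat C1 carbonyl and attacks anti to the C10–C5 bond while the other face is covered by bridgehead C5 and its axial C6 methylene; C8 follows from C9 through the suprafacial addition, and the C14 methoxy centre is later erased. The step needs π-facial selectivity, secured as just described, and chemoselectivity for C8=C9 over a hetero-cycloaddition at the C1 ketone, secured by the unactivated neopentyl character of C1. Dilute acid then cleaves the silyl enol ether of 17 and eliminates methanol, leaving the C12 ketone conjugated with C13=C14.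

Step 10
Reactants: 18 ring-A enone
Product: 19 13-iodo enone
Conditions: I2 (2 equiv), pyridine/CH2Cl2, 0 °C → rt
Reagents that add atoms: iodine, II
Why: α-Iodination of an enone by a Baylis–Hillman-type addition, iodination and elimination sequence with pyridine, well known for 4,4-disubstituted cyclohexenones, which marks only C13 because the C1 ketone has no conjugated alkene.

Step 11
Reactants: 19 13-iodo enone; 20 isopropenylboronic acid pinacol ester
Product: 21 13-isopropenyl enone
Conditions: PdCl2(dppf) (5 mol%), K3PO4 (2 equiv), THF/H2O, 40 °C
Reagents that add atoms: none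
Why: Suzuki–Miyaura coupling of a 2-iodoenone with an alkenylboronate, in which oxidative addition into the activated C13–I bond is fast at mild temperature and the hindered carbonyl groups on the quaternary C8 resist the phosphate base.

Step 12
Reactants: 21 13-isopropenyl enone
Product: 22 C12 ketone with equatorial isopropenyl group at C13 (H13 on the face opposite to H9)
Conditions: [(Ph3P)CuH]6 (0.5 equiv), H2O (5 equiv), degassed toluene, rt
Reagents that add atoms: none
Why: Copper hydride conjugate reduction, in which hydride goes to C14 only (the isopropenyl group is cross-conjugated, and isolated alkenes and saturated ketones are inert) and water protonates the copper dienolate at the α-carbon C13 to give the equatorial side chain on the ring-A chair that keeps C10 equatorial; this is also the more stable epimer, so any axial epimer can drain into it through the enol.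

Step 13
Reactants: 22 C12 ketone
Product: 23 C12 tosylhydrazone
Conditions: TsNHNH2 (1.05 equiv), MeOH, rt
Reagents that add atoms: p-toluenesulfonyl hydrazide, Cc1ccc(cc1)S(=O)(=O)NN
Why: Hydrazone condensation, selective for C12 because C1 sits between the quaternary C10 and the bicyclic cage, with ene-hydrazine tautomerism able only to move a residual axial C13 epimer to the equatorial one.

Step 14
Reactants: 23 tosylhydrazone
Product: 24 C12-deoxygenated lactone ester (C12H2; isopropenyl at C13; methyl ester at C8)
Conditions: catecholborane (2.5 equiv), CHCl3, −10 °C; then NaOAc·3H2O, 60 °C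
Reagents that add atoms: none
Why: Caglioti-type deoxygenation in its catecholborane variant, in which hydroboration of C=N, acetate-induced loss of sulfinate and extrusion of N2 from the alkyl diazene replace C12=N by CH2 under near-neutral conditions that spare lactone, ester, C1 ketone and the 1,1-disubstituted alkene, after which C13 can no longer epimerise.

Step 15
Reactants: 24 lactone ester
Product: 25 cis-fused isopropenyl lactone (H8 cis to H9)
Conditions: LiCl (5 equiv), H2O (3 equiv), DMSO, 140 °C
Reagents that add atoms: none
Why: Krapcho dealkoxycarbonylation, in which chloride demethylates the ester, CO2 is lost and the lactone enolate is protonated at C8; since C8–H stays exchangeable in the hot medium the outcome is thermodynamic and favours the cis fusion, because a trans fusion would force C11 into a syn-pentane clash with the axial C6 methylene.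

Step 16
Reactants: 25 isopropenyl lactone
Product: 26 allylic alcohol (C17H2OH on C15=C16H2)
Conditions: SeO2 (0.5 equiv), t-BuOOH (2 equiv), CH2Cl2, 0 °C → rt
Reagents that add atoms: selenium dioxide, O=[Se]=O; tert-butyl hydroperoxide, CC(C)(C)OO
Why: SeO2 allylic oxidation (ene reaction then [2,3]-sigmatropic shift), run sub-stoichiometric in selenium at room temperature so that the C2 methylene next to the ketone is left alone; the methyl C–H bonds react because C13–H lies in the alkene plane in the preferred rotamer and cannot overlap with the π bond.

Step 17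
Reactants: 26 allylic alcohol
Product: 28 target acid CNP0268721.1, via enal 27 (not isolated)
Conditions: TEMPO (10 mol%), PhI(OAc)2 (1.1 equiv), CH2Cl2, rt; then t-BuOH/H2O, 2-methyl-2-butene, NaH2PO4, NaClO2, 0 °C → rt
Reagents that add atoms: sodium chlorite, [Na+].[O-]Cl=O
Why: Oxoammonium oxidation of the allylic alcohol to the enal and Pinnick oxidation in the same flask, a pair that leaves ketone, lactone and the electron-poor alkene alone and epimerises nothing in the weakly acidic buffer.

Compound list
1 | 4,4-dimethylcyclohexa-2,5-dien-1-one | CC1(C)C=CC(=O)C=C1 | starting material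
2 | potassium vinyltrifluoroborate | C=C[B-](F)(F)F.[K+] | starting material
3 | (S)-4,4-dimethyl-5-vinylcyclohex-2-en-1-one | C=C[C@@H]1CC(=O)C=CC1(C)C | intermediate
4 | benzyl chloromethyl ether | ClCOCc1ccccc1 | starting material
5 | (5R,6S)-6-(benzyloxymethyl)-4,4-dimethyl-5-vinylcyclohex-2-en-1-one | c1ccccc1COC[C@H]1C(=O)C=CC(C)(C)[C@@H]1C=C | intermediate
6 | formaldehyde (monomer from paraformaldehyde) | C=O | starting material
7 | (5S,6S)-6-(benzyloxymethyl)-6-(hydroxymethyl)-4,4-dimethyl-5-vinylcyclohex-2-en-1-one | OC[C@@]1(COCc2ccccc2)C(=O)C=CC(C)(C)[C@@H]1C=C | intermediate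
8 | methyl malonyl chloride (methyl 3-chloro-3-oxopropanoate) | COC(=O)CC(=O)Cl | starting material
9 | C20 methyl malonate ester of 7 | COC(=O)CC(=O)OC[C@@]1(COCc2ccccc2)C(=O)C=CC(C)(C)[C@@H]1C=C | intermediate
10 | C6 aldehyde from 9 | COC(=O)CC(=O)OC[C@@]1(COCc2ccccc2)C(=O)C=CC(C)(C)[C@@H]1C=O | intermediate
11 | C6 hydroxy enone | COC(=O)CC(=O)OC[C@@]1(COCc2ccccc2)C(=O)C=CC(C)(C)[C@@H]1CO | intermediate
12 | oxa-bridged ketone with C9H2OBn and C20 malonate | COC(=O)CC(=O)OC[C@@]1(COCc2ccccc2)C(=O)C[C@@H]2OC[C@H]1C2(C)C | intermediate
13 | oxa-bridged ketone with C9H2OH and C20 malonate | COC(=O)CC(=O)OC[C@@]1(CO)C(=O)C[C@@H]2OC[C@H]1C2(C)C | intermediate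
14 | C9 keto aldehyde | COC(=O)CC(=O)OC[C@@]1(C=O)C(=O)C[C@@H]2OC[C@H]1C2(C)C | intermediate
15 | spiro 3-methoxycarbonyl-5,6-dihydropyran-2-one dienophile (3S,5S,10S) | COC(=O)C1=C[C@]2(COC1=O)C(=O)C[C@@H]3OC[C@H]2C3(C)C | intermediate
16 | (E)-1-methoxy-3-(trimethylsilyloxy)buta-1,3-diene | CO/C=C/C(=C)O[Si](C)(C)C | starting material
17 | primary cycloadduct: C12 silyl enol ether with C14 methoxy group (C14 configuration inconsequential and left open) | C[Si](C)(C)OC1=CC(OC)[C@@]2(C(=O)OC)[C@@H](C1)[C@]3(COC2=O)C(=O)C[C@@H]4OC[C@H]3C4(C)C | intermediate
18 | cis-fused ring-A enone with C8 methyl ester | O=C1C=C[C@@]2(C(=O)OC)[C@@H](C1)[C@]3(COC2=O)C(=O)C[C@@H]4OC[C@H]3C4(C)C | intermediate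
19 | 13-iodo enone | O=C1C(I)=C[C@@]2(C(=O)OC)[C@@H](C1)[C@]3(COC2=O)C(=O)C[C@@H]4OC[C@H]3C4(C)C | intermediate
20 | isopropenylboronic acid pinacol ester | CC(=C)B1OC(C)(C)C(C)(C)O1 | starting material
21 | 13-isopropenyl enone | O=C1C(C(C)=C)=C[C@@]2(C(=O)OC)[C@@H](C1)[C@]3(COC2=O)C(=O)C[C@@H]4OC[C@H]3C4(C)C | intermediate
22 | C12 ketone with equatorial 13-isopropenyl group | O=C1[C@@H](C(C)=C)C[C@@]2(C(=O)OC)[C@@H](C1)[C@]3(COC2=O)C(=O)C[C@@H]4OC[C@H]3C4(C)C | intermediate
23 | C12 tosylhydrazone of 22 (C=N geometry open) | Cc1ccc(cc1)S(=O)(=O)NN=C1[C@@H](C(C)=C)C[C@@]2(C(=O)OC)[C@@H](C1)[C@]3(COC2=O)C(=O)C[C@@H]4OC[C@H]3C4(C)C | intermediate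
24 | C12-deoxygenated lactone ester | C=C(C)[C@@H]1CC[C@@H]2[C@@](C1)(C(=O)OC)C(=O)OC[C@]21C(=O)C[C@@H]2OC[C@H]1C2(C)C | intermediate
25 | cis-fused isopropenyl lactone | C=C(C)[C@@H]1CC[C@@H]2[C@H](C1)C(=O)OC[C@]21C(=O)C[C@@H]2OC[C@H]1C2(C)C | intermediate
26 | C17 allylic alcohol | C=C(CO)[C@@H]1CC[C@@H]2[C@H](C1)C(=O)OC[C@]21C(=O)C[C@@H]2OC[C@H]1C2(C)C | intermediate
27 | C17 enal | C=C(C=O)[C@@H]1CC[C@@H]2[C@H](C1)C(=O)OC[C@]21C(=O)C[C@@H]2OC[C@H]1C2(C)C | intermediate
28 | CNP0268721.1, (3S,5S,8S,9R,10S,13R) | C=C(C(=O)O)[C@@H]1CC[C@@H]2[C@H](C1)C(=O)OC[C@]21C(=O)C[C@@H]2OC[C@H]1C2(C)C | target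

Total steps: 17. Longest linear sequence: 17 steps, from 1.

Steps most likely to fail

Step 9. Bond formation between a neopentyl C9 and a fully substituted C8 may be slower than Lewis-acid decomposition of the acid-labile diene. The reaction may also stop after the first (Michael-type) bond, or the two faces may be told apart too weakly. The fallback sets out from 15 and keeps the same two bonds, but uses 2-(trimethylsilyloxy)buta-1,3-diene. Its unsubstituted terminus meets C8 with less strain, and it tolerates long heating without a Lewis acid (toluene, sealed tube, 130 °C). The adduct is isolated as the C12 silyl enol ether F1, whose C12=C13 position is fixed by the cycloaddition. A separate Saegusa–Ito dehydrogenation (Pd(OAc)2, MeCN, rt) then places the alkene at C13=C14, and the route is rejoined at 18.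

Step 3. The β-benzyloxy enolate may expel benzyloxide on the way to the aldolate, the hindered aldolate may revert, or attack may occur on both faces. The fallback sets out from 5 and avoids any anionic enolate. Soft enolisation (TMSOTf, Et3N, CH2Cl2, 0 °C) gives the 2-silyloxy diene F2, which is isolated. It is then submitted to a Mukaiyama aldol reaction with aqueous formaldehyde (Sc(OTf)3 10 mol%, THF, rt). The neutral nucleophile cannot eliminate, the adduct is released as the free alcohol, and the route is rejoined at 7.

Step 13. Condensation at the α-branched C12 ketone may be slow. During it the C15=C16 alkene may drift into conjugation, or the C1 ketone may begin to react, and the diazene stage of step 14 depends on a clean hydrazone. The fallback sets out from 22 and removes the oxygen by a radical route. NaBH4 (MeOH, −40 °C) reduces the more accessible C12 ketone to the C12 alcohol F3. 1,1′-Thiocarbonyldiimidazole (DMAP, toluene, 80 °C) gives the imidazolylthiocarbonate F4. Barton–McCombie reduction (Bu3SnH at high concentration, AIBN, toluene, 90 °C) lets hydrogen transfer outrun closure of the homoallyl radical onto the side-chain alkene, and the route is rejoined at 24.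

Further compounds
F1 | step 9 | C12 silyl enol ether from 15 and 2-(trimethylsilyloxy)buta-1,3-diene (C12=C13; C14H2) | C[Si](C)(C)OC1=CC[C@@]2(C(=O)OC)[C@@H](C1)[C@]3(COC2=O)C(=O)C[C@@H]4OC[C@H]3C4(C)C
F2 | step 3 | (S)-configured 2-silyloxy diene of 5 (C1(OTMS)=C10; C2=C3) | C=C[C@@H]1C(COCc2ccccc2)=C(O[Si](C)(C)C)C=CC1(C)C
F3 | step 13 | C12 alcohol of 22 (C12 epimers, configuration inconsequential) | OC1[C@@H](C(C)=C)C[C@@]2(C(=O)OC)[C@@H](C1)[C@]3(COC2=O)C(=O)C[C@@H]4OC[C@H]3C4(C)C
F4 | step 13 | C12 O-(imidazol-1-ylthiocarbonyl) derivative of F3 | S=C(OC1[C@@H](C(C)=C)C[C@@]2(C(=O)OC)[C@@H](C1)[C@]3(COC2=O)C(=O)C[C@@H]4OC[C@H]3C4(C)C)n1ccnc1
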